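The readings are simulated for an exercise, noise included.

Millimolar-hours are our clock for J, and f is J as a fraction of the X charged.

| flask | X | D | remark | time |
|---|---|---|---|---|
| Saturday's | 58 mM | 7.3 mM (held) | run made earlier |  |
| flask | 39 mM | 7.3 mM (held) |  | 8.0 d |
- Saturday's (time / h: J / %, X / %): 5.00: 20, 82; 15.0: 46, 57; 25.0: 50, 39; 40.0: 51, 29

(standard deviation of a reading: 2 percentage points)
- the numbers in the tables scatter by 2 percentage points (one standard deviation)
- at the start none of D is in solution
- Q is what D becomes in solution
1. amount of J at 8.0 d, in percent of the X charged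
2. concentration of Q in solution at 8.0 d, in percent of saturation

1. In Saturday's run X + J sinks from 89.0 % to 80.0 % between 25.0 h and 40.0 h, while J stands near 51 %. We assume this loss is second-order in J. Integrated, the reciprocal of f then climbs linearly with charge times time, at a slope we call the loss constant 0.406 /M/h, a reading with wide scatter.

2. What must be known well? Saturation is the same in both runs, 7.3 mM, and does not enter this sum. A starting J lower by the gap between 46 % and 51 % gives 23.4 %. The loss constant, off by a factor 2 either way, gives 33.2 % or 16.3 %, so in this reckoning it moves the answer further than the start does.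

3. We assume the flask reaches Saturday's last J at the same charge times time. Carried on from there, our flask reckoning gives 24.6 %, with the 29 % of X in Saturday's last reading left uncounted.

4. The forecast says 12 % and 95 %: “A rough linear fit gives slow decay of about 0.013 /h, which leaves J near 10% at 192 h.” Its J stands lower than our 24.6 %.

5. The flask gives 28.8 % and 97.8 %.

    D ⇌ Q, rate k1*(csat - [Q]) (kL = 0.332 /h)
    Q ⇌ E (K = 2.40, k = 0.00985 /h)
    X + Q ⇌ J + G (K = 7.44, k = 76.4 /M/h)
    J + G → Z (k = 0.466 /M/h)

In the flask, X + Q into J + G ran while X stood, with half its turnover done by 0.455 d and J at 57.4 % at 0.800 d. In the flask J + G into Z took 65.0 % of the charge by 8.0 d, J's half-life by this step going from 3.0 d at 0.616 d to 5.5 d at 8.00 d. At 8.00 d in the flask G stood at 11.2 mM beside 11.2 mM of J. For the neighbour charged with 23 mM, 0.406 /M/h reckons J at 35.6 %. That neighbour holds 37.5 % of its charge as J at 8.00 d.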